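**Retrosynthetic overview**

1. The target comes from its 4-deoxo analogue by a final allylic C–H oxidation of the cyclohexene ring. The enone C=O is deferred so that the ring-forming step meets only one Michael acceptor.
2. The 1,2-dioxane is made by a one-pot formal [4+2]: C4–C5 by radical γ-alkylation of a tiglate-derived vinylketene silyl acetal with a β-peroxy primary iodide, then O2–C3 by peroxide-anion oxa-Michael closure onto the enoate so formed.
3. Enabling feature: dioxane C3 is the β-carbon and C4 the γ-carbon of the exocyclic 2-methylpropanoate, so C1–C4 with the 2-methyl group are one tiglate unit. C6 is a fully substituted O–O-bearing carbon, and its neighbour C5 is a CH2 with no β-hydrogen.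
4. The C5/C6/O–O unit comes from the (S)-epoxide of dihydro-β-ionone (asymmetric Corey–Chaykovsky), opened by H2O2 at the tertiary carbon with inversion; the CH2OH then becomes CH2I.
5. Ring order: the carbocycle is bought with dihydro-β-ionone; the 1,2-dioxane is the only ring made (step 6).

Key step: step 6

Assumption: the antipode of the LaLi3 tris(binaphthoxide) catalyst (step 1) and the pseudoenantiomeric series of the cinchona ammonium salt (step 6) are chosen so that the drawn configurations result; the (S)-binaphthoxide complex and the cinchonidinium salt are written for definiteness.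

**Route**

Step 1
Reactants: 1 dihydro-β-ionone
Product: 2 (S)-2-methyl-2-[2-(2,6,6-trimethylcyclohex-1-en-1-yl)ethyl]oxirane
Conditions: LaLi3[(S)-binaphthoxide]3 (5 mol%), tris(2,4,6-trimethoxyphenyl)phosphine oxide (5 mol%), dimethylsulfoxonium methylide (1.2 equiv, preformed THF solution), 5 Å MS, THF, rt
Reagents that add atoms: dimethylsulfoxonium methylide C[S+](C)(=O)[CH2-]
Why: Catalytic asymmetric Corey–Chaykovsky epoxidation of a methyl ketone, in which the La/Li binaphthoxide complex binds ketone and ylide and tells the CH3 flank from the CH2CH2R flank, so that methylene is delivered to one carbonyl face and the quaternary centre (later C6) is set as (S).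

Step 2
Reactants: 2 (S)-epoxide
Product: 3 (R)-2-hydroperoxy-2-methyl-4-(2,6,6-trimethylcyclohex-1-en-1-yl)butan-1-ol
Conditions: H2O2 (anhydrous, in Et2O, 10 equiv), H3PMo12O40 (2 mol%), Et2O, 0 °C
Reagents that add atoms: hydrogen peroxide OO
Why: Heteropolyacid-catalysed perhydrolysis of a 2,2-disubstituted epoxide, in which H2O2 attacks the tertiary carbon from the side opposite the breaking C–O bond, so the C–OOH centre should form with inversion ((S)-2 to (R)-3) and the CH2OH marks the future C5.

Step 3
Reactants: 3 (R)-hydroxy hydroperoxide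
Product: 4 (R)-2-methyl-2-(triethylsilylperoxy)-4-(2,6,6-trimethylcyclohex-1-en-1-yl)butan-1-ol
Conditions: Et3SiCl (1.05 equiv), Et3N (1.2 equiv), CH2Cl2, −40 to −20 °C
Reagents that add atoms: chlorotriethylsilane CC[Si](Cl)(CC)CC
Why: Chemoselective O-silylation, because the hydroperoxide is more acidic and more nucleophilic (α-effect) than the neopentyl-type primary alcohol, which reacts slowly with Et3SiCl when no nucleophilic catalyst is present.

Step 4
Reactants: 4 (R)-silylperoxy alcohol
Product: 6 (R)-triethyl{[1-iodo-2-methyl-4-(2,6,6-trimethylcyclohex-1-en-1-yl)butan-2-yl]peroxy}silane, via neopentyl triflate 5 (not isolated)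
Conditions: Tf2O (1.1 equiv), 2,6-lutidine (1.5 equiv), CH2Cl2, −78 °C; then Bu4NI (2 equiv), −78 to 20 °C
Reagents that add atoms: tetrabutylammonium iodide CCCC[N+](CCCC)(CCCC)CCCC.[I-]; trifluoromethanesulfonic anhydride O=S(=O)(OS(=O)(=O)C(F)(F)F)C(F)(F)F (its atoms stay in 5 only)
Why: Triflation of the hindered primary alcohol followed by SN2 displacement with iodide, the triflate being a good enough leaving group to make substitution at the neopentyl-type carbon feasible at low temperature, with the stereocentre untouched.

Step 5
Reactants: 7 methyl tiglate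
Product: 9 tert-butyl[(1-methoxy-2-methylbuta-1,3-dien-1-yl)oxy]dimethylsilane, via lithium dienolate 8 (not isolated)
Conditions: LiN(i-Pr)2 (1.1 equiv), DMPU, THF, −78 °C; then t-BuMe2SiCl, −78 to 0 °C
Reagents that add atoms: tert-butyldimethylsilyl chloride CC(C)(C)[Si](C)(C)Cl; lithium diisopropylamide [Li+].CC(C)[N-]C(C)C (lithium stays in 8 only)
Why: γ-Deprotonation of the enoate and O-silylation of the dienolate, the standard preparation of vinylketene silyl acetals used as vinylogous Mukaiyama donors; the ketene acetal geometry is of no consequence.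

Step 6
Reactants: 6 (R)-iodide; 9 vinylketene silyl acetal
Product: 12 methyl (2R)-2-[(3R,6R)-6-methyl-6-[2-(2,6,6-trimethylcyclohex-1-en-1-yl)ethyl]-1,2-dioxan-3-yl]propanoate, via enoate silyl peroxide 10 (not isolated), via peroxide anion 11 (not isolated)
Conditions: Mn2(CO)10 (10 mol%), 9 (5 equiv), 2,6-lutidine (1.5 equiv), PhCF3, 405 nm LEDs, 0 °C; volatiles removed; then CsF (4 equiv), N-(9-anthracenylmethyl)-O-allylcinchonidinium bromide (10 mol%), t-BuOH (3 equiv), toluene, −20 °C
Reagents that add atoms: none
Why: Proposed new method: light-induced homolysis of Mn2(CO)10 gives the Mn(CO)5 radical, which abstracts iodine from 6; the primary β-silylperoxy alkyl radical adds to the free CH2 terminus of s-trans diene 9, and the 1,1-dioxygenated allyl radical takes iodine back from IMn(CO)5 and collapses, with loss of t-BuMe2SiI, to (E)-enoate 10 (new C4–C5 bond). Fluoride carried into toluene by the chiral ammonium cation then cleaves the Si–O bond, and peroxide anion 11, held as an ion pair, adds to the enoate β-carbon in a 6-exo-trig oxa-Michael closure through a chair-like transition state with the ester arm equatorial (new O2–C3 bond), after which the ester enolate is protonated by t-BuOH. The closest known reaction types are Mn2(CO)10-mediated iodine-atom-transfer additions of unactivated alkyl iodides, photoredox γ-alkylation of silyl dienol ethers with activated halides, fluoride- or amine-triggered hydroperoxide oxa-Michael closure of 1,2-dioxanes onto enoates, and ion-pair-controlled conjugate addition of peroxide anions in phase-transfer Weitz–Scheffer epoxidation. C3 is to be set by the chiral cation, which shields one face of the enoate in the ion pair; the C6 centre is 1,4-remote and its methyl and CH2CH2R groups are sterically alike, so no useful substrate bias is expected and the catalyst has to decide. C2 is to be set by protonation of the exocyclic enolate in its A(1,3)-minimised conformer (C3–H eclipsing the enolate) from the face of the peroxide oxygen, anti to the ring CH2, which gives the 2,3-anti (2R,3R) relationship. The step needs γ- over α-attack on 9 (secured by the free CH2 terminus against the fully substituted C1), radical addition ahead of the 3-exo attack of the radical on its own O–O bond (secured by a large excess of 9 at 0 °C), and a single Michael acceptor for 11 (secured by keeping the carbocycle at the alkene oxidation level until step 7).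

Step 7
Reactants: 12 4-deoxo dioxane ester
Product: 13 diacarperoxide A
Conditions: Rh2(cap)4 (dirhodium tetrakis(caprolactamate), 1 mol%), t-BuOOH (70% in water, 8 equiv), 1,2-dichloroethane, 40 °C
Reagents that add atoms: tert-butyl hydroperoxide CC(C)(C)OO
Why: Allylic oxidation by a tert-butylperoxyl radical chain at the only unhindered ring CH2 next to the methyl-bearing alkene carbon, as in the conversion of β-ionone-type rings into their 4-oxo derivatives, while the dialkyl peroxide, the ester and the three stereocentres are not involved.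

**Compound list**

1 | dihydro-β-ionone, 4-(2,6,6-trimethylcyclohex-1-en-1-yl)butan-2-one | CC(=O)CCC1=C(C)CCCC1(C)C | starting material
2 | (S)-2-methyl-2-[2-(2,6,6-trimethylcyclohex-1-en-1-yl)ethyl]oxirane | C[C@]1(CCC2=C(C)CCCC2(C)C)CO1 | intermediate
3 | (R)-2-hydroperoxy-2-methyl-4-(2,6,6-trimethylcyclohex-1-en-1-yl)butan-1-ol | OC[C@@](C)(CCC1=C(C)CCCC1(C)C)OO | intermediate
4 | (R)-2-methyl-2-(triethylsilylperoxy)-4-(2,6,6-trimethylcyclohex-1-en-1-yl)butan-1-ol | OC[C@@](C)(CCC1=C(C)CCCC1(C)C)OO[Si](CC)(CC)CC | intermediate
5 | (R)-2-methyl-2-(triethylsilylperoxy)-4-(2,6,6-trimethylcyclohex-1-en-1-yl)butyl trifluoromethanesulfonate | O=S(=O)(OC[C@@](C)(CCC1=C(C)CCCC1(C)C)OO[Si](CC)(CC)CC)C(F)(F)F | intermediate (not isolated)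
6 | (R)-triethyl{[1-iodo-2-methyl-4-(2,6,6-trimethylcyclohex-1-en-1-yl)butan-2-yl]peroxy}silane | IC[C@@](C)(CCC1=C(C)CCCC1(C)C)OO[Si](CC)(CC)CC | intermediate
7 | methyl tiglate, methyl (E)-2-methylbut-2-enoate | C/C=C(\C)C(=O)OC | starting material
8 | lithium dienolate of methyl tiglate (lithium 1-methoxy-2-methylbuta-1,3-dien-1-olate) | [Li+].C=CC(C)=C(OC)[O-] | intermediate (not isolated)
9 | tert-butyl[(1-methoxy-2-methylbuta-1,3-dien-1-yl)oxy]dimethylsilane (mixture of ketene acetal geometries) | C=CC(C)=C(OC)O[Si](C)(C)C(C)(C)C | intermediate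
10 | methyl (2E,6S)-2,6-dimethyl-6-(triethylsilylperoxy)-8-(2,6,6-trimethylcyclohex-1-en-1-yl)oct-2-enoate | COC(=O)/C(C)=C/CC[C@@](C)(CCC1=C(C)CCCC1(C)C)OO[Si](CC)(CC)CC | intermediate (not isolated)
11 | peroxide anion of 10 after loss of the silyl group (ion pair with the chiral ammonium cation) | COC(=O)/C(C)=C/CC[C@@](C)(CCC1=C(C)CCCC1(C)C)O[O-] | intermediate (not isolated)
12 | methyl (2R)-2-[(3R,6R)-6-methyl-6-[2-(2,6,6-trimethylcyclohex-1-en-1-yl)ethyl]-1,2-dioxan-3-yl]propanoate | COC(=O)[C@H](C)[C@H]1CC[C@@](C)(CCC2=C(C)CCCC2(C)C)OO1 | intermediate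
13 | diacarperoxide A, methyl (2R)-2-[(3R,6R)-6-methyl-6-[2-(2,6,6-trimethyl-3-oxocyclohex-1-en-1-yl)ethyl]-1,2-dioxan-3-yl]propanoate | COC(=O)[C@H](C)[C@H]1CC[C@@](C)(CCC2=C(C)C(=O)CCC2(C)C)OO1 | target

**Step count**

Total step count: 7 (steps 1–4, 6 and 7 in the main line; step 5 makes the two-carbon partner).
Longest linear sequence: 6 steps (1, 2, 3, 4, 6, 7).

**Steps most likely to fail, with fallbacks**

Step 6 (proposed new method). Three processes may defeat it:
- The primary radical may attack its own O–O bond (epoxide formation with loss of a silyloxyl radical) faster than it adds to 9.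
- Iodine return to the electron-rich allyl radical may be too slow to sustain turnover.
- In the second stage, facial selection at C3 by the ion pair or the direction of protonation at C2 may be poor.

The fallback uses only known chemistry; it sets out from alcohol 4 and comes back to the route at 12. Alcohol 4 is oxidised with Dess–Martin periodinane (NaHCO3, CH2Cl2, 0 °C) to (R)-2-methyl-2-(triethylsilylperoxy)-4-(2,6,6-trimethylcyclohex-1-en-1-yl)butanal F1, which has no α-hydrogen. Horner–Wadsworth–Emmons olefination with methyl (E)-4-(diethoxyphosphoryl)-2-methylbut-2-enoate and LiN(SiMe3)2 (THF, −78 to 0 °C) gives the (2E,4E,6R)-dienoate F2. Diimide (KO2CN=NCO2K, AcOH, MeOH, 0 °C) should saturate the disubstituted 4,5-double bond ahead of the trisubstituted enoate and the tetrasubstituted ring alkene, which gives 10 as an isolated compound. HF·pyridine (THF, 0 °C) frees the (2E,6S)-hydroperoxy enoate F3, and Et2NH in CF3CH2OH closes the dioxane. Compound 12 is then separated from its C2/C3 isomers by HPLC.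

Step 2. Three processes may defeat it:
- Ionisation to a free tertiary cation, with loss of configuration.
- A 1,2-hydride shift to the aldehyde (Meinwald rearrangement).
- Oxygen transfer from molybdenum peroxo species to the tetrasubstituted alkene.

The fallback installs the tertiary hydroperoxide by oxetane perhydrolysis and removes the extra carbon afterwards; it sets out from 1 and comes back at 6. Ketone 1 is treated with the same LaLi3[(S)-binaphthoxide]3 catalyst and an excess of dimethylsulfoxonium methylide (rt, then 45 °C), so that the epoxide is ring-expanded in the same pot to (S)-2-methyl-2-[2-(2,6,6-trimethylcyclohex-1-en-1-yl)ethyl]oxetane F4. Lewis acid-catalysed perhydrolysis (ethereal H2O2, Me3SiOSO2CF3 cat., −78 to 0 °C) should open it at the tertiary carbon with inversion to the (R)-3-hydroperoxy-3-methylpentan-1-ol F5. Et3SiOSO2CF3 and 2,6-lutidine give the bis-silyl compound F6. Swern oxidation converts the primary silyl ether directly into the (R)-3-(silylperoxy) aldehyde F7, and Pinnick oxidation (NaClO2, NaH2PO4, 2-methyl-2-butene) gives the (R)-acid F8. The acid is converted with N-hydroxypyridine-2-thione and dicyclohexylcarbodiimide into the Barton ester F9, which on irradiation with CHI3 undergoes Barton decarboxylative iodination to 6.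

Step 7. Three processes may defeat it:
- Hydrogen abstraction at the side-chain allylic CH2 or at the allylic methyl group.
- Over-oxidation.
- Radical- or base-induced cleavage of the dioxane.

The fallback moves the oxidation in front of the ring formation; it sets out from 6 and comes back at 13. Iodide 6 is oxidised with CrO3 and 3,5-dimethylpyrazole (CH2Cl2, −20 °C) to the (R)-oxo iodide F10. The conditions of step 6 then lead through the oxo enoate silyl peroxide F11 and its peroxide anion F12 directly to 13. The price is a second, strongly hindered Michael acceptor beside the enoate during the closure.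

**Further compounds**

F1 | step 6 | (R)-2-methyl-2-(triethylsilylperoxy)-4-(2,6,6-trimethylcyclohex-1-en-1-yl)butanal | O=C[C@@](C)(CCC1=C(C)CCCC1(C)C)OO[Si](CC)(CC)CC
F2 | step 6 | methyl (2E,4E,6R)-2,6-dimethyl-6-(triethylsilylperoxy)-8-(2,6,6-trimethylcyclohex-1-en-1-yl)octa-2,4-dienoate | COC(=O)/C(C)=C/C=C/[C@@](C)(CCC1=C(C)CCCC1(C)C)OO[Si](CC)(CC)CC
F3 | step 6 | methyl (2E,6S)-6-hydroperoxy-2,6-dimethyl-8-(2,6,6-trimethylcyclohex-1-en-1-yl)oct-2-enoate | COC(=O)/C(C)=C/CC[C@@](C)(CCC1=C(C)CCCC1(C)C)OO
F4 | step 2 | (S)-2-methyl-2-[2-(2,6,6-trimethylcyclohex-1-en-1-yl)ethyl]oxetane | C[C@]1(CCC2=C(C)CCCC2(C)C)CCO1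
F5 | step 2 | (R)-3-hydroperoxy-3-methyl-5-(2,6,6-trimethylcyclohex-1-en-1-yl)pentan-1-ol | OCC[C@@](C)(CCC1=C(C)CCCC1(C)C)OO
F6 | step 2 | (R)-triethyl{[3-methyl-3-(triethylsilylperoxy)-5-(2,6,6-trimethylcyclohex-1-en-1-yl)pentyl]oxy}silane | CC[Si](CC)(CC)OCC[C@@](C)(CCC1=C(C)CCCC1(C)C)OO[Si](CC)(CC)CC
F7 | step 2 | (R)-3-methyl-3-(triethylsilylperoxy)-5-(2,6,6-trimethylcyclohex-1-en-1-yl)pentanal | O=CC[C@@](C)(CCC1=C(C)CCCC1(C)C)OO[Si](CC)(CC)CC
F8 | step 2 | (R)-3-methyl-3-(triethylsilylperoxy)-5-(2,6,6-trimethylcyclohex-1-en-1-yl)pentanoic acid | OC(=O)C[C@@](C)(CCC1=C(C)CCCC1(C)C)OO[Si](CC)(CC)CC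
F9 | step 2 | 2-thioxopyridin-1(2H)-yl (R)-3-methyl-3-(triethylsilylperoxy)-5-(2,6,6-trimethylcyclohex-1-en-1-yl)pentanoate | S=C1C=CC=CN1OC(=O)C[C@@](C)(CCC2=C(C)CCCC2(C)C)OO[Si](CC)(CC)CC
F10 | step 7 | (R)-3-[4-iodo-3-methyl-3-(triethylsilylperoxy)butyl]-2,4,4-trimethylcyclohex-2-en-1-one | IC[C@@](C)(CCC1=C(C)C(=O)CCC1(C)C)OO[Si](CC)(CC)CC
F11 | step 7 | methyl (2E,6S)-2,6-dimethyl-6-(triethylsilylperoxy)-8-(2,6,6-trimethyl-3-oxocyclohex-1-en-1-yl)oct-2-enoate | COC(=O)/C(C)=C/CC[C@@](C)(CCC1=C(C)C(=O)CCC1(C)C)OO[Si](CC)(CC)CC
F12 | step 7 | peroxide anion of F11 after loss of the silyl group | COC(=O)/C(C)=C/CC[C@@](C)(CCC1=C(C)C(=O)CCC1(C)C)O[O-]
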